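Follow the fraction of substrate left, not the fraction of target made.

the same everywhere: substrate 20 mM
- blue: precatalyst 2 µM; the very flask that is asked about, followed so far
- flask: precatalyst 2.0 µM; time 15 d

- blue (time / d: target / %, substrate / %): 0.0833: 35, 61; 0.250: 93, 4; 0.833: 95, 1; 2.00: 91, 0; 6.00: 78, 2

(readings scatter by 1.5 percentage points)

- what was read earlier has a scatter of 1.5 percentage points, one standard deviation

* the best time, 15 d at the latest, for target
* the amount of target, in percent of the substrate charged, at that time

1. In this flask the substrate left fell from 61% to 4% between the first two readings. That is a making rate of 16.3 d⁻¹, so I read a making time of 0.0612 d.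
2. Target then fell from 95% to 78%, a first-order loss of 0.0382 d⁻¹. That gives a loss time of 26.2 d, far longer than the making time.
3. With target near the whole charge, making equals loss when the fraction left equals the ratio of these times. I call this the stop fraction: 0.233%.
4. Starting from the 4% left at 0.250 d, I reckoned the flask would reach it at 0.424 d. Taking off the stop fraction and the loss up to then left 98.1%.
5. The forecast gave 0.45 d and 96%: “The maximum comes where formation equals loss”. Its amount is lower than mine.
6. The flask gave 98.0% at 0.362 d, with 0.228% substrate left, level with the stop fraction.

    target ⇌ isomer of the product (K = 0.440, k = 8.40 × 10⁻⁷ s⁻¹)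
    substrate + enzyme → target + enzyme, rate k2*[substrate]*[enzyme]/(1 + ([substrate]/Km2) + ([target]/Kp2)) (12.0 mM, 6.30 mM, k = 3300 M⁻¹ s⁻¹)
    precatalyst ⇌ enzyme (K = 2.10, k = 8.30 × 10⁻⁶ s⁻¹)

The neighbour flask was charged with 50 mM of substrate, and I had no reading of its making time, so I reckoned no stop fraction for it. The sum from step 4 still applies to it: its best is the whole charge less the substrate left and the isomer of the product made by then. Its best was 97.2%, so those two together took more in the neighbour flask than in this flask: 2.80% against 2.00%.

Readings and results were generated by integration from invented constants, noise included.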